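**Conventions.** TBS = tert-butyldimethylsilyl, TES = triethylsilyl, TMS = trimethylsilyl. Labdane numbering is used for the terpenoid part throughout: C1–C10 decalin, C11 on C9, C17 on C8, C18/C19 on C4, C20 on C10. α/β mean below/above the decalin drawn with C20 up. The quinone ring atoms are called Q1–Q6: Q1 is the carbonyl next to the methoxy-bearing Q2, Q3 is CH, Q4 is the second carbonyl, Q5 carries the chromonyl group, Q6 is CH.

## Analysis of the target

Dichrostachine B joins a labdane diterpene to an oxidised flavone. The terpenoid half is a trans-fused decalin (rings A and B) with a quaternary C10 next to the gem-dimethyl C4, an equatorial 2α-hydroxyl, an equatorial 7β-hydroxyl allylic to the exocyclic C8=C17 methylene, and the C9 side chain β, cis to C20. C11 links C9 to C12 of a cyclohexene (ring C, C12–C15 with the C13 methyl). Ring C is cis-fused to a 2-methoxy-ene-1,4-dione (ring D), whose quaternary ring-fusion carbon carries a 5,7-dihydroxychromon-2-yl group. There are eight stereocentres: C2, C5, C7, C9 and C10 in the decalin, and C12 plus the two ring-fusion carbons. In the second group C11, the chromonyl group and the ring-fusion hydrogen lie on one face, which is what endo addition of a 12Z-labda-8(17),12,14-triene to the aryl-bearing double bond of a methoxy-p-quinone would give. The two groups are separated by the C11 methylene, so their mutual configuration cannot be relayed through a ring. The sensitive groups are the exocyclic allylic alcohol (acid), the enedione with its vinylogous ester and epimerisable ring-fusion CH (base, nucleophiles), and the phenols. The hard parts are the congested C4–C5–C10 array with four contiguous decalin stereocentres, the Z-diene, and the remote stereocontrol in the last bond formation. The strategy rests on ring B: oxygen on C7, the one-carbon unit C17 on C8 and the side-chain carbon C11 on C9 next to quaternary C10. This is the pattern left when a 2-oxygenated diene (C5=C6–C7(O)=C8–C17) adds to a β-methyl enal (C11–C9=C10–C20) that is tied to it through C1–C4.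

## Retrosynthetic reasoning

**42 to 35 and 41.** The C12–Q5 and C15–Q6 bonds of ring C are cut in a retro-Diels–Alder sense. This separates the two halves, removes three stereocentres at once, and matches the endo adduct of the 12Z-diene 35 with quinone 41. Placing this bond formation last means the sensitive adduct never sees a deprotection. The forward reaction has to deliver the regiochemistry, the endo mode and the correct diene face.

**41 to 40, then to 38 and 37 (from 36).** The quinone carbonyls are traced to the two para-related methoxy groups of a 2′,4′,5′-trimethoxy B ring (oxidative demethylation). Flavone 40 is cut at the C2–C3 enolate bond and the pyranone C–O bond, which leads to the acetophenone 38 and the acid chloride 37 via diketone 39.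

**35 to 34, 33, 32, then to 26 and 29.** The terminal C14=C15 bond comes from methylenation of Z-enal 33. The C11–C12 single bond is cut next, not the C12=C13 double bond. This way the Z geometry arrives ready-made in the three-carbon iodide 29 (from 27), and C11 is exactly the carbon the key step delivers as a formyl group. The forward reaction is an sp3–sp2 coupling that must keep the alkene geometry.

**26 back to 19 (via 25, 24, 22, 21, 20).** These are functional-group changes on ring B. The 7β-hydroxyl comes from axial hydride addition to exocyclic enone 24. The enone comes from the α-methyl ketone by selenation at C8 and selenoxide elimination. The iodide comes from the primary alcohol. Every group of the key-step product is used: the C7 enol ether as the ketone, the C8 methyl as the future methylene, the C9 formyl group as C11.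

**19 and 17 to 16 (key disconnection).** The C5–C10 and C8–C9 bonds are cut together. Ring B is the Diels–Alder retron, and because the dienophile is tethered through C1–C4, the same cut opens ring A. The result is a linear trienal with one stereocentre. Cutting elsewhere (for example only in ring B) would leave a chiral, fully substituted cyclohexane to be made first.

**16 to 14, 13, then to 11 and 12.** The formyl carbon is disconnected last (C9–C11, formylation of alkenyllithium 15). This lets the dienol ether be made from enone 13 while no other carbonyl is present. The C5=C6 bond is a Horner–Wadsworth–Emmons disconnection to aldehyde 11 and phosphonate 12.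

**11 to 9, 7, 6, 5, then to 1 and 2.** The E-trisubstituted alkenyl iodide is traced to a terminal alkyne by syn methylmetalation (C10–C20 bond), which fixes the geometry that a ketone olefination would not. The alkyne arm and the nitrile arm are attached to the two carbons flanking the stereocentre of 2 by two successive epoxide openings, so the only stereocentre of the precursor is bought.

## Alternatives that were turned down

**Alternative 1:** Late construction of the chromone. The pyranone is cut at the alkyne–carbonyl, carbonyl–aryl and O1–C2 bonds. In the forward sense the angular terminal alkyne A2, the iodophenol A3 and one carbon from a carbonylative palladium/copper coupling give the protected natural product A1.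
- For: the ring C/D cycloaddition leading to A2 would use a far smaller and more reactive dienophile than 41, and the polar flavone appears only at the end. On dienophile reactivity this plan is stronger than the chosen one.
- Against: the alkyne sits on a quaternary carbon, and the aryl iodide of A3 is flanked by two ortho oxygens, so both coupling events are hindered. The phenol oxygen can also close in the 5-exo sense, giving a benzofuranone instead of the pyranone. The enedione and its epimerisable CH must survive amine base and palladium. A1 still needs acidic acetal cleavage next to an allylic alcohol and a vinylogous ester.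
- Comparison: it adds three operations to the most advanced intermediate and leaves the decalin problem untouched. The chosen route instead ends with the cycloaddition itself, on unprotected partners.

**Alternative 2:** Ring B is cut at C9–C10 and C7–C8. The but-2-ynoate ester A5 of a chiral-pool vinylcyclohexenol would undergo an ester-tethered intramolecular Diels–Alder reaction to the bridged lactone A4.
- For: ring A with the C2 stereocentre and the gem-dimethyl group is bought, and the covalent tether delivers the dienophile to the α face, so C10 is set with certainty. On security of absolute control at C10 and on cost of the starting ring this plan is at least as strong as the chosen one.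
- Against: the diene terminus C10 is fully substituted and the alkyne is only ester-activated, so forcing conditions and a strained bridged product are expected. A4 has C5 and C9 trigonal, no oxygen at C7, and the C8 alkene inside the ring. Two face-selective reductions of hindered alkenes next to quaternary carbons, an allylic oxidation and an alkene transposition would follow.
- Comparison: by count, more operations are needed to reach the level of 25 than the six that lead there from 17. The chosen key step sets C5, C9 and C10 and places O7, C17 and C11 in one step.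

**Alternative 3:** Polyene cyclisation. The C4–C5 and C9–C10 bonds are cut. Epoxide A7 would be opened by a titanocene chloride (trivalent titanium) to a tertiary radical that closes both rings and ends as the exocyclic alkene of A6.
- For: this is the shortest entry to a trans-decalin with the correct C5/C9/C10 configuration, the C8 methylene and an oxygenated C11. On step count to the bicycle and on direct delivery of the exocyclic alkene it is stronger than the chosen strategy.
- Against: the hydroxyl of A6 is at C3, while the target has oxygen at C2 and none at C3. A 1,2-transposition of oxygen next to the neopentyl C4 with control of the 2α configuration is required. C7 still needs allylic oxidation and inversion. The enantiopure epoxide A7 needs its own asymmetric step, and radical cascades of this kind end in several ways.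
- Comparison: the chosen route spends its steps before the key step, but builds the C2 and C7 oxygens into the acyclic precursor, so none is spent on moving oxygen around a finished skeleton.

Key step: step 9

## Remarks before the steps

- Assumption: the C8 configurations written for 19 and 20 (8α-methyl, equatorial) and for 22 and 23 (selenium 8α, anti to C20) are the expected ones. C8 becomes trigonal in 21 and in 24, so nothing downstream depends on them.
- Assumption: acid chloride 37 is prepared from the acid (step 22) rather than bought.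

## Route

Step 1
Reactants: 1 isobutyronitrile; 2 (S)-epichlorohydrin
Product: 5 2,2-dimethyl-3-[(2S)-oxiran-2-yl]propanenitrile, via lithiated isobutyronitrile 3 (not isolated), via lithium chlorohydrinate 4 (not isolated)
Conditions: LDA, THF, −78 °C; then 2, −78 °C → rt
Reagents that add atoms: none
Why: Nitrile anion 3 opens the epoxide of 2 at the unsubstituted carbon (faster than displacement of chloride), and alkoxide 4 then closes onto the chloromethyl group (intramolecular Williamson reaction), so the C–O stereocentre is never touched and one enantiomer of 5 results. The nitrile α-carbon is quaternary, so no second deprotonation or cyclopropane formation can follow.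

Step 2
Reactants: 5 2,2-dimethyl-3-[(2S)-oxiran-2-yl]propanenitrile
Product: 6 (4R)-4-hydroxy-2,2-dimethylhept-6-ynenitrile
Conditions: HC≡CH, n-BuLi, THF, −78 °C; BF3·OEt2; then 5, −78 °C
Reagents that add atoms: acetylene (C#C)
Why: BF3-promoted opening of a terminal epoxide by lithium acetylide at the primary carbon (SN2). At −78 °C the boron-bound alkoxide does not add to the γ-nitrile, and the stereocentre is again untouched.

Step 3
Reactants: 6 (4R)-4-hydroxy-2,2-dimethylhept-6-ynenitrile
Product: 7 (4R)-4-[(tert-butyldimethylsilyl)oxy]-2,2-dimethylhept-6-ynenitrile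
Conditions: TBSCl, imidazole, DMF, rt
Reagents that add atoms: tert-butyldimethylsilyl chloride (CC(C)(C)[Si](C)(C)Cl)
Why: Standard silylation of a secondary alcohol. It prevents lactol or cyclic ether formation once the nitrile is reduced, and makes the C2 oxygen the bulky equatorial control element of the key step.

Step 4
Reactants: 7 (4R)-4-[(tert-butyldimethylsilyl)oxy]-2,2-dimethylhept-6-ynenitrile
Product: 9 (4S,6E)-4-[(tert-butyldimethylsilyl)oxy]-7-iodo-2,2,6-trimethylhept-6-enenitrile, via alkenyldimethylalane 8 (not isolated)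
Conditions: Me3Al (3 equiv), Cp2ZrCl2 (0.3 equiv), CH2Cl2, 0 °C → rt; then I2, THF, −30 → 0 °C
Reagents that add atoms: trimethylaluminium (C[Al](C)C); iodine (II)
Why: Negishi carboalumination adds methyl and aluminium syn across the terminal alkyne with methyl on the internal carbon, and iodinolysis of the C–Al bond goes with retention, which fixes the E geometry (methyl cis to iodine) that later becomes the E-enal. The hindered tertiary nitrile is expected only to bind Me3Al, hence the excess.

Step 5
Reactants: 9 (4S,6E)-4-[(tert-butyldimethylsilyl)oxy]-7-iodo-2,2,6-trimethylhept-6-enenitrile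
Product: 11 (4S,6E)-4-[(tert-butyldimethylsilyl)oxy]-7-iodo-2,2,6-trimethylhept-6-enal, via N-aluminoaldimine 10 (not isolated)
Conditions: DIBAL-H, CH2Cl2, −78 °C; then aq. tartaric acid, 0 °C
Reagents that add atoms: water (O)
Why: DIBAL-H adds once to the nitrile to give the N-alumino aldimine, which is stable at −78 °C, and mild aqueous acid releases the aldehyde. The alkenyl iodide and silyl ether are inert, and the aldehyde has no α-hydrogen.

Step 6
Reactants: 11 (4S,6E)-4-[(tert-butyldimethylsilyl)oxy]-7-iodo-2,2,6-trimethylhept-6-enal; 12 diethyl (2-oxobutyl)phosphonate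
Product: 13 (4E,8S,10E)-8-[(tert-butyldimethylsilyl)oxy]-11-iodo-6,6,10-trimethylundeca-4,10-dien-3-one
Conditions: Ba(OH)2·8H2O, THF/H2O (40:1), rt
Reagents that add atoms: none
Why: Horner–Wadsworth–Emmons reaction of a β-ketophosphonate. The stabilised anion gives the E-enone, and the hindered, non-enolisable aldehyde cannot self-condense.

Step 7
Reactants: 13 (4E,8S,10E)-8-[(tert-butyldimethylsilyl)oxy]-11-iodo-6,6,10-trimethylundeca-4,10-dien-3-one
Product: 14 tert-butyl{[(1E,4S,7E,9Z)-1-iodo-2,6,6-trimethyl-9-[(triethylsilyl)oxy]undeca-1,7,9-trien-4-yl]oxy}dimethylsilane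
Conditions: TESOTf, Et3N, CH2Cl2, −78 → 0 °C
Reagents that add atoms: triethylsilyl triflate (CC[Si](CC)(CC)OS(=O)(=O)C(F)(F)F)
Why: Soft enolisation of the ethyl ketone. The γ-carbon (C4) is quaternary, so only α′-deprotonation is possible, and the Z silyl enol ether (methyl cis to oxygen, "outside" in the s-cis diene) is the usual outcome of this method. TES is used in place of TMS so that the diene survives handling and the Lewis acid.

Step 8
Reactants: 14 tert-butyl{[(1E,4S,7E,9Z)-1-iodo-2,6,6-trimethyl-9-[(triethylsilyl)oxy]undeca-1,7,9-trien-4-yl]oxy}dimethylsilane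
Product: 16 (2E,5R,8E,10Z)-5-[(tert-butyldimethylsilyl)oxy]-3,7,7-trimethyl-10-[(triethylsilyl)oxy]dodeca-2,8,10-trienal, via alkenyllithium 15 (not isolated)
Conditions: t-BuLi (2.1 equiv), Et2O, −78 °C; DMF, −78 → 0 °C; pH 7 buffer
Reagents that add atoms: N,N-dimethylformamide (CN(C)C=O)
Why: Iodine–lithium exchange of the alkenyl iodide is faster at −78 °C than attack on either silyl group and goes with retention, and formylation of 15 gives the E-enal. The enal is made only after the dienol ether, so ketone enolisation never competes with an enal.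

Step 9
Reactants: 16 (2E,5R,8E,10Z)-5-[(tert-butyldimethylsilyl)oxy]-3,7,7-trimethyl-10-[(triethylsilyl)oxy]dodeca-2,8,10-trienal
Product: 17 2α-[(tert-butyldimethylsilyl)oxy]-7-[(triethylsilyl)oxy]-12,13,14,15,16-pentanorlabd-6-en-11-al (5α-H, 8β-methyl, 9β-formyl, 10β-methyl)
Conditions: Me2AlCl (1.2 equiv), CH2Cl2, −78 → −20 °C; Et3N, then aq. NaHCO3
Reagents that add atoms: none
Why: Me2AlCl binds the formyl oxygen and lowers the enal LUMO, and the diene and tethered dienophile combine in a concerted, asynchronous [4+2] cycloaddition in which C5–C10 bonding runs ahead of C8–C9. The closest known reaction types are Lewis-acid-promoted intramolecular Diels–Alder reactions of 2,8,10-trienals to trans-decalins and Lewis-acid-promoted cycloadditions of 2-silyloxydienes with β,β-disubstituted enals and enones. Ring B is the cyclohexene made by the two new σ bonds; ring A is closed by the C5–C10 bond alone, in the fused mode, with the four-carbon tether C1–C4 folded as a chair. At C9/C10 the E geometry of the enal is transferred suprafacially, so C20 and the formyl group are cis. At C5/C10 the aluminium-bound formyl group sits endo, which forces the tether exo and gives the trans ring fusion. At C8 the Z enol ether holds C17 outside, so it ends cis to the endo formyl group (8β); this centre is erased later. The absolute sense comes from C2: its silyloxy group takes the equatorial position on the chair tether, because the axial alternative is syn-diaxial to both the C19 and C20 methyls, and this fixes the diene face. The step needs endo over exo (Lewis acid, low temperature), one π-face (C2), and cycloaddition over silyl transfer or Mukaiyama-type addition at C8 (mild dialkylaluminium chloride, TES group, no small-ring Michael closure possible); the regiochemistry is fixed by the tether although it pairs the nucleophilic diene carbon C8 with the enal α-carbon.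

Step 10
Reactants: 17 2α-[(tert-butyldimethylsilyl)oxy]-7-[(triethylsilyl)oxy]-12,13,14,15,16-pentanorlabd-6-en-11-al
Product: 19 2α-[(tert-butyldimethylsilyl)oxy]-11-hydroxy-12,13,14,15,16-pentanorlabdan-7-one (8α-methyl), via hydroxy enol ether 18 (not isolated)
Conditions: NaBH4, THF/EtOH, −20 °C; acetone; then K2CO3, MeOH, rt
Reagents that add atoms: none
Why: Borohydride reduces the aldehyde chemoselectively while C7 is still masked as the TES enol ether, which should survive the short cold reduction. Methanolysis under K2CO3 then unmasks the ketone and equilibrates C8 to the equatorial 8α-methyl epimer (the 8β epimer has a syn-diaxial methyl/methyl interaction with C20), leaving the secondary TBS ether intact.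

Step 11
Reactants: 19 2α-[(tert-butyldimethylsilyl)oxy]-11-hydroxy-12,13,14,15,16-pentanorlabdan-7-one
Product: 20 2α-[(tert-butyldimethylsilyl)oxy]-11-iodo-12,13,14,15,16-pentanorlabdan-7-one (8α-methyl)
Conditions: I2, PPh3, imidazole, PhMe/MeCN, rt → 60 °C
Reagents that add atoms: iodine (II)
Why: Appel-type iodination of the primary alcohol by SN2 on the alkoxyphosphonium ion. The β-branched position needs warming, and the iodide formed is for the same reason inert to the reagents of steps 12–16.

Step 12
Reactants: 20 2α-[(tert-butyldimethylsilyl)oxy]-11-iodo-12,13,14,15,16-pentanorlabdan-7-one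
Product: 21 2α-[(tert-butyldimethylsilyl)oxy]-11-iodo-7-[(trimethylsilyl)oxy]-12,13,14,15,16-pentanorlabd-7-ene
Conditions: TMSCl, NaI, Et3N, MeCN, rt → 40 °C
Reagents that add atoms: trimethylsilyl chloride (C[Si](C)(C)Cl)
Why: Equilibrating silylation with TMSI formed in the flask should give the more substituted, tetrasubstituted C7=C8 enol ether, as with other α-methyl cyclohexanones. No free enolate is formed, so the γ-iodide cannot be displaced to a cyclopropane.

Step 13
Reactants: 21 2α-[(tert-butyldimethylsilyl)oxy]-11-iodo-7-[(trimethylsilyl)oxy]-12,13,14,15,16-pentanorlabd-7-ene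
Product: 22 2α-[(tert-butyldimethylsilyl)oxy]-11-iodo-8α-(phenylselanyl)-12,13,14,15,16-pentanorlabdan-7-one (8β-methyl)
Conditions: PhSeCl, CH2Cl2, −78 °C
Reagents that add atoms: benzeneselenenyl chloride (Cl[Se]c1ccccc1)
Why: Electrophilic selenenylation of a silyl enol ether is regiospecific for the enol carbon C8. Selenium is expected to enter from the α face, anti to the axial C20 methyl.

Step 14
Reactants: 22 2α-[(tert-butyldimethylsilyl)oxy]-11-iodo-8α-(phenylselanyl)-12,13,14,15,16-pentanorlabdan-7-one
Product: 24 2α-[(tert-butyldimethylsilyl)oxy]-11-iodo-12,13,14,15,16-pentanorlabd-8(17)-en-7-one, via selenoxide 23 (not isolated)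
Conditions: 30% H2O2, pyridine, CH2Cl2, 0 °C → rt
Reagents that add atoms: none
Why: Oxidation to selenoxide 23 and spontaneous syn elimination (selenoxide elimination). Elimination into the ring would need the C8–Se and C9–H bonds eclipsed, which also eclipses the C8 methyl with C11 inside the rigid trans-decalin and would give a tetrasubstituted enone, whereas a C17 hydrogen is reached by simple rotation, so the exocyclic enone should dominate.

Step 15
Reactants: 24 2α-[(tert-butyldimethylsilyl)oxy]-11-iodo-12,13,14,15,16-pentanorlabd-8(17)-en-7-one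
Product: 25 2α-[(tert-butyldimethylsilyl)oxy]-11-iodo-12,13,14,15,16-pentanorlabd-8(17)-en-7β-ol
Conditions: NaBH4, CeCl3·7H2O, MeOH, −40 °C
Reagents that add atoms: none
Why: Luche reduction gives 1,2-addition to the α-methylene ketone. Hydride enters axially from the α face, where only H-5 and H-9 are syn-axial, so the new hydroxyl is equatorial, that is 7β.

Step 16
Reactants: 25 2α-[(tert-butyldimethylsilyl)oxy]-11-iodo-12,13,14,15,16-pentanorlabd-8(17)-en-7β-ol
Product: 26 2α,7β-bis[(tert-butyldimethylsilyl)oxy]-11-iodo-12,13,14,15,16-pentanorlabd-8(17)-ene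
Conditions: TBSOTf, 2,6-lutidine, CH2Cl2, −78 → 0 °C
Reagents that add atoms: tert-butyldimethylsilyl triflate (CC(C)(C)[Si](C)(C)OS(=O)(=O)C(F)(F)F)
Why: Silylation of the secondary allylic alcohol with the silyl triflate. It is needed because step 18 uses t-BuLi.

Step 17
Reactants: 27 propargyl alcohol
Product: 29 (Z)-3-iodo-2-methylprop-2-en-1-ol, via alkenylmagnesium alkoxide 28 (not isolated)
Conditions: MeMgBr (2.5 equiv), CuI (10 mol%), THF, −10 °C → rt; then I2, −10 °C
Reagents that add atoms: methylmagnesium bromide (C[Mg]Br); iodine (II)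
Why: Copper-catalysed anti carbomagnesiation of a propargylic alcohol: the alkoxide holds magnesium on the terminal carbon cis to CH2O, and iodinolysis with retention gives the Z iodide in which iodine and CH2OH are cis.

Step 18
Reactants: 26 2α,7β-bis[(tert-butyldimethylsilyl)oxy]-11-iodo-12,13,14,15,16-pentanorlabd-8(17)-ene; 29 (Z)-3-iodo-2-methylprop-2-en-1-ol
Product: 32 (12Z)-2α,7β-bis[(tert-butyldimethylsilyl)oxy]-15-norlabda-8(17),12-dien-14-ol, via alkyllithium 30 (not isolated), via lithium methoxyborinate 31 (not isolated)
Conditions: t-BuLi (2.1 equiv), Et2O, −78 °C; B-methoxy-9-BBN, THF, −78 °C → rt; then 29, PdCl2(dppf), AsPh3, K3PO4 (3 M aq.), DMF, rt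
Reagents that add atoms: none
Why: Iodine–lithium exchange, capture by the borinate ester and B-alkyl Suzuki–Miyaura coupling of ate complex 31 with the alkenyl iodide, a sequence known for β-branched primary iodides and Z-alkenyl iodides. The sp2 partner couples with retention, so C11 and C14 end up cis (12Z).

Step 19
Reactants: 32 (12Z)-2α,7β-bis[(tert-butyldimethylsilyl)oxy]-15-norlabda-8(17),12-dien-14-ol
Product: 33 (12Z)-2α,7β-bis[(tert-butyldimethylsilyl)oxy]-15-norlabda-8(17),12-dien-14-al
Conditions: Dess–Martin periodinane, NaHCO3, CH2Cl2, 0 °C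
Reagents that add atoms: none
Why: Buffered Dess–Martin oxidation of the allylic alcohol is fast and non-acidic, which should keep the Z-enal from isomerising. The crude aldehyde is used at once.

Step 20
Reactants: 33 (12Z)-2α,7β-bis[(tert-butyldimethylsilyl)oxy]-15-norlabda-8(17),12-dien-14-al
Product: 34 (12Z)-2α,7β-bis[(tert-butyldimethylsilyl)oxy]labda-8(17),12,14-triene
Conditions: Ph3PCH3Br, KHMDS, THF, 0 °C; then 33, −78 → 0 °C
Reagents that add atoms: methyltriphenylphosphonium bromide (C[P+](c1ccccc1)(c1ccccc1)c1ccccc1.[Br-])
Why: Wittig methylenation of the aldehyde. The C12=C13 geometry is not involved and should be retained, because addition of the ylide to the aldehyde is faster than γ-deprotonation.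

Step 21
Reactants: 34 (12Z)-2α,7β-bis[(tert-butyldimethylsilyl)oxy]labda-8(17),12,14-triene
Product: 35 (12Z)-labda-8(17),12,14-triene-2α,7β-diol
Conditions: TBAF, THF, rt → 45 °C
Reagents that add atoms: none
Why: Fluoride cleaves both secondary TBS ethers, and the diene and exocyclic allylic alcohol are stable to it. Doing this before the cycloaddition spares the sensitive adduct any deprotection.

Step 22
Reactants: 36 2,4,5-trimethoxybenzoic acid
Product: 37 2,4,5-trimethoxybenzoyl chloride
Conditions: (COCl)2, DMF (cat.), CH2Cl2, 0 °C → rt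
Reagents that add atoms: oxalyl chloride (O=C(Cl)C(=O)Cl)
Why: Standard acid chloride formation through the chloroiminium catalyst. The product is used crude.

Step 23
Reactants: 38 2′,4′,6′-trihydroxyacetophenone; 37 2,4,5-trimethoxybenzoyl chloride
Product: 40 5,7-dihydroxy-2-(2,4,5-trimethoxyphenyl)-4H-chromen-4-one, via β-diketone 39 (not isolated)
Conditions: LiHMDS (4.5 equiv), THF, −78 °C; 37, −78 °C → rt; aq. HCl; then H2SO4 (cat.), AcOH, 95 °C
Reagents that add atoms: none
Why: The polyanion of 38 (three phenoxides and the ketone enolate) is C-acylated at the enolate carbon by 37 (Claisen-type acylation). Acid then closes the pyranone of 39 by addition of the ortho phenol oxygen to the aryl ketone and dehydration, a known protecting-group-free route to 5,7-dihydroxyflavones.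

Step 24
Reactants: 40 5,7-dihydroxy-2-(2,4,5-trimethoxyphenyl)-4H-chromen-4-one
Product: 41 2-(5,7-dihydroxy-4-oxo-4H-chromen-2-yl)-5-methoxy-1,4-benzoquinone
Conditions: (NH4)2Ce(NO3)6 (2.5 equiv), MeCN/H2O (4:1), 0 °C
Reagents that add atoms: water (O)
Why: Oxidative demethylation: the electron-rich 1,2,4-trimethoxyaryl ring is oxidised to its radical cation, water attacks the two para-related methoxy-bearing carbons and methanol leaves, while the 4′-methoxy group stays as the vinylogous ester. The chelated, acyl-deactivated ring A of the chromone is much harder to oxidise.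

Step 25
Reactants: 35 (12Z)-labda-8(17),12,14-triene-2α,7β-diol; 41 2-(5,7-dihydroxy-4-oxo-4H-chromen-2-yl)-5-methoxy-1,4-benzoquinone
Product: 42 dichrostachine B
Conditions: 41 (1.5 equiv), CF3CH2OH, 40 °C, dark, argon
Reagents that add atoms: none
Why: Intermolecular Diels–Alder reaction at the Q5=Q6 bond, the only quinone double bond not deactivated as a vinylogous ester. Endo approach of the enedione puts the inside C11 substituent of the Z-diene trans to the quinone carbons and cis to the chromonyl group, while the chromonyl group and H on Q6 stay cis. Bonding of the unsubstituted terminus C15 to Q6 (β to the Q4 carbonyl and δ to the chromone carbonyl, both activated by hydrogen bonding from the solvent) gives the required regiochemistry; the diene face is chosen only by the remote decalin, so the other endo diastereomer is expected as well and would be removed by chromatography.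

## Compound list

1 | isobutyronitrile | CC(C)C#N | starting material
2 | (S)-epichlorohydrin | ClC[C@@H]1CO1 | starting material
3 | lithiated isobutyronitrile (2-lithio-2-methylpropanenitrile) | [Li]C(C)(C)C#N | intermediate
4 | lithium (2S)-1-chloro-4-cyano-4-methylpentan-2-olate | ClC[C@@H]([O-])CC(C)(C)C#N.[Li+] | intermediate
5 | 2,2-dimethyl-3-[(2S)-oxiran-2-yl]propanenitrile | N#CC(C)(C)C[C@H]1CO1 | intermediate
6 | (4R)-4-hydroxy-2,2-dimethylhept-6-ynenitrile | N#CC(C)(C)C[C@H](O)CC#C | intermediate
7 | (4R)-4-[(tert-butyldimethylsilyl)oxy]-2,2-dimethylhept-6-ynenitrile | N#CC(C)(C)C[C@H](O[Si](C)(C)C(C)(C)C)CC#C | intermediate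
8 | (4S,6E)-4-[(tert-butyldimethylsilyl)oxy]-7-(dimethylalumanyl)-2,2,6-trimethylhept-6-enenitrile | N#CC(C)(C)C[C@H](O[Si](C)(C)C(C)(C)C)C/C(C)=C/[Al](C)C | intermediate
9 | (4S,6E)-4-[(tert-butyldimethylsilyl)oxy]-7-iodo-2,2,6-trimethylhept-6-enenitrile | N#CC(C)(C)C[C@H](O[Si](C)(C)C(C)(C)C)C/C(C)=C/I | intermediate
10 | N-(diisobutylalumanyl) aldimine of aldehyde 11 | CC(C)C[Al](CC(C)C)N=CC(C)(C)C[C@H](O[Si](C)(C)C(C)(C)C)C/C(C)=C/I | intermediate
11 | (4S,6E)-4-[(tert-butyldimethylsilyl)oxy]-7-iodo-2,2,6-trimethylhept-6-enal | O=CC(C)(C)C[C@H](O[Si](C)(C)C(C)(C)C)C/C(C)=C/I | intermediate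
12 | diethyl (2-oxobutyl)phosphonate | CCC(=O)CP(=O)(OCC)OCC | starting material
13 | (4E,8S,10E)-8-[(tert-butyldimethylsilyl)oxy]-11-iodo-6,6,10-trimethylundeca-4,10-dien-3-one | CCC(=O)/C=C/C(C)(C)C[C@H](O[Si](C)(C)C(C)(C)C)C/C(C)=C/I | intermediate
14 | tert-butyl{[(1E,4S,7E,9Z)-1-iodo-2,6,6-trimethyl-9-[(triethylsilyl)oxy]undeca-1,7,9-trien-4-yl]oxy}dimethylsilane | C/C=C(O[Si](CC)(CC)CC)/C=C/C(C)(C)C[C@H](O[Si](C)(C)C(C)(C)C)C/C(C)=C/I | intermediate
15 | (1E)-alkenyllithium formed from 14 by iodine–lithium exchange | C/C=C(O[Si](CC)(CC)CC)/C=C/C(C)(C)C[C@H](O[Si](C)(C)C(C)(C)C)C/C(C)=C/[Li] | intermediate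
16 | (2E,5R,8E,10Z)-5-[(tert-butyldimethylsilyl)oxy]-3,7,7-trimethyl-10-[(triethylsilyl)oxy]dodeca-2,8,10-trienal | O=C/C=C(\C)C[C@@H](O[Si](C)(C)C(C)(C)C)CC(C)(C)/C=C/C(O[Si](CC)(CC)CC)=C/C | intermediate
17 | 2α-[(tert-butyldimethylsilyl)oxy]-7-[(triethylsilyl)oxy]-12,13,14,15,16-pentanorlabd-6-en-11-al (5α-H, 8β-methyl, 9β-formyl, 10β-methyl) | C[C@H]1C(O[Si](CC)(CC)CC)=C[C@H]2C(C)(C)C[C@H](O[Si](C)(C)C(C)(C)C)C[C@]2(C)[C@H]1C=O | intermediate
18 | 2α-[(tert-butyldimethylsilyl)oxy]-7-[(triethylsilyl)oxy]-12,13,14,15,16-pentanorlabd-6-en-11-ol (8β-methyl) | C[C@H]1C(O[Si](CC)(CC)CC)=C[C@H]2C(C)(C)C[C@H](O[Si](C)(C)C(C)(C)C)C[C@]2(C)[C@H]1CO | intermediate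
19 | 2α-[(tert-butyldimethylsilyl)oxy]-11-hydroxy-12,13,14,15,16-pentanorlabdan-7-one (8α-methyl) | C[C@@H]1C(=O)C[C@H]2C(C)(C)C[C@H](O[Si](C)(C)C(C)(C)C)C[C@]2(C)[C@H]1CO | intermediate
20 | 2α-[(tert-butyldimethylsilyl)oxy]-11-iodo-12,13,14,15,16-pentanorlabdan-7-one (8α-methyl) | C[C@@H]1C(=O)C[C@H]2C(C)(C)C[C@H](O[Si](C)(C)C(C)(C)C)C[C@]2(C)[C@H]1CI | intermediate
21 | 2α-[(tert-butyldimethylsilyl)oxy]-11-iodo-7-[(trimethylsilyl)oxy]-12,13,14,15,16-pentanorlabd-7-ene | CC1=C(O[Si](C)(C)C)C[C@H]2C(C)(C)C[C@H](O[Si](C)(C)C(C)(C)C)C[C@]2(C)[C@H]1CI | intermediate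
22 | 2α-[(tert-butyldimethylsilyl)oxy]-11-iodo-8α-(phenylselanyl)-12,13,14,15,16-pentanorlabdan-7-one (8β-methyl) | C[C@@]1([Se]c3ccccc3)C(=O)C[C@H]2C(C)(C)C[C@H](O[Si](C)(C)C(C)(C)C)C[C@]2(C)[C@H]1CI | intermediate
23 | selenoxide of 22 (8α-phenylseleninyl) | C[C@@]1([Se](=O)c3ccccc3)C(=O)C[C@H]2C(C)(C)C[C@H](O[Si](C)(C)C(C)(C)C)C[C@]2(C)[C@H]1CI | intermediate
24 | 2α-[(tert-butyldimethylsilyl)oxy]-11-iodo-12,13,14,15,16-pentanorlabd-8(17)-en-7-one | C=C1C(=O)C[C@H]2C(C)(C)C[C@H](O[Si](C)(C)C(C)(C)C)C[C@]2(C)[C@H]1CI | intermediate
25 | 2α-[(tert-butyldimethylsilyl)oxy]-11-iodo-12,13,14,15,16-pentanorlabd-8(17)-en-7β-ol | C=C1[C@@H](O)C[C@H]2C(C)(C)C[C@H](O[Si](C)(C)C(C)(C)C)C[C@]2(C)[C@H]1CI | intermediate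
26 | 2α,7β-bis[(tert-butyldimethylsilyl)oxy]-11-iodo-12,13,14,15,16-pentanorlabd-8(17)-ene | C=C1[C@@H](O[Si](C)(C)C(C)(C)C)C[C@H]2C(C)(C)C[C@H](O[Si](C)(C)C(C)(C)C)C[C@]2(C)[C@H]1CI | intermediate
27 | propargyl alcohol | C#CCO | starting material
28 | bromomagnesium (Z)-3-(bromomagnesio)-2-methylprop-2-en-1-olate | C/C(CO[Mg]Br)=C/[Mg]Br | intermediate
29 | (Z)-3-iodo-2-methylprop-2-en-1-ol | C/C(CO)=C/I | intermediate
30 | 11-lithio-2α,7β-bis[(tert-butyldimethylsilyl)oxy]-12,13,14,15,16-pentanorlabd-8(17)-ene | C=C1[C@@H](O[Si](C)(C)C(C)(C)C)C[C@H]2C(C)(C)C[C@H](O[Si](C)(C)C(C)(C)C)C[C@]2(C)[C@H]1C[Li] | intermediate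
31 | lithium B-methoxy-B-(C11-alkyl)-9-borabicyclo[3.3.1]nonane ate complex of 30 | C=C1[C@@H](O[Si](C)(C)C(C)(C)C)C[C@H]2C(C)(C)C[C@H](O[Si](C)(C)C(C)(C)C)C[C@]2(C)[C@H]1C[B-]1(OC)C2CCCC1CCC2.[Li+] | intermediate
32 | (12Z)-2α,7β-bis[(tert-butyldimethylsilyl)oxy]-15-norlabda-8(17),12-dien-14-ol | C=C1[C@@H](O[Si](C)(C)C(C)(C)C)C[C@H]2C(C)(C)C[C@H](O[Si](C)(C)C(C)(C)C)C[C@]2(C)[C@H]1C/C=C(/C)CO | intermediate
33 | (12Z)-2α,7β-bis[(tert-butyldimethylsilyl)oxy]-15-norlabda-8(17),12-dien-14-al | C=C1[C@@H](O[Si](C)(C)C(C)(C)C)C[C@H]2C(C)(C)C[C@H](O[Si](C)(C)C(C)(C)C)C[C@]2(C)[C@H]1C/C=C(/C)C=O | intermediate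
34 | (12Z)-2α,7β-bis[(tert-butyldimethylsilyl)oxy]labda-8(17),12,14-triene | C=C1[C@@H](O[Si](C)(C)C(C)(C)C)C[C@H]2C(C)(C)C[C@H](O[Si](C)(C)C(C)(C)C)C[C@]2(C)[C@H]1C/C=C(/C)C=C | intermediate
35 | (12Z)-labda-8(17),12,14-triene-2α,7β-diol | C=C1[C@@H](O)C[C@H]2C(C)(C)C[C@H](O)C[C@]2(C)[C@H]1C/C=C(/C)C=C | intermediate
36 | 2,4,5-trimethoxybenzoic acid | COc1cc(OC)c(C(=O)O)cc1OC | starting material
37 | 2,4,5-trimethoxybenzoyl chloride | COc1cc(OC)c(C(=O)Cl)cc1OC | intermediate
38 | 2′,4′,6′-trihydroxyacetophenone | CC(=O)c1c(O)cc(O)cc1O | starting material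
39 | 1-(2,4,6-trihydroxyphenyl)-3-(2,4,5-trimethoxyphenyl)propane-1,3-dione | COc1cc(OC)c(C(=O)CC(=O)c2c(O)cc(O)cc2O)cc1OC | intermediate
40 | 5,7-dihydroxy-2-(2,4,5-trimethoxyphenyl)-4H-chromen-4-one | COc1cc(OC)c(-c2cc(=O)c3c(O)cc(O)cc3o2)cc1OC | intermediate
41 | 2-(5,7-dihydroxy-4-oxo-4H-chromen-2-yl)-5-methoxy-1,4-benzoquinone | COC1=CC(=O)C(c2cc(=O)c3c(O)cc(O)cc3o2)=CC1=O | intermediate
42 | dichrostachine B | C=C1[C@@H](O)C[C@H]2C(C)(C)C[C@H](O)C[C@]2(C)[C@H]1C[C@@H]1C(C)=CC[C@H]2C(=O)C(OC)=CC(=O)[C@@]12c1cc(=O)c2c(O)cc(O)cc2o1 | target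

## Step count and least certain steps

Total step count: 25. Longest linear sequence: 21 steps (steps 1–16, 18–21 and 25). Step 17 and steps 22–24 are side branches.

**Step 9 (key step).** The C5–C10 bond joins a neopentyl carbon to a quaternary one, so the cycloaddition may be slow. Lewis-acid-induced loss or transfer of the TES group and Mukaiyama-type bond formation at C8 could then overtake it, and endo selectivity would erode if warming is needed.

Fallback, from aldehyde 11 back to hydroxy ketone 19: the oxygen at C7 is introduced after the cycloaddition instead of before. Aldehyde 11 would be olefinated with the lithium anion of diethyl (E)-but-2-en-1-ylphosphonate to the oxygen-free diene tert-butyl{[(1E,4S,7E,9E)-1-iodo-2,6,6-trimethylundeca-1,7,9-trien-4-yl]oxy}dimethylsilane F1. Iodine–lithium exchange and formylation as in step 8 would give (2E,5R,8E,10E)-5-[(tert-butyldimethylsilyl)oxy]-3,7,7-trimethyldodeca-2,8,10-trienal F2, which has no Lewis-acid-labile group. Me2AlCl would cyclise it through the same endo, equatorial-silyloxy transition state to 2α-[(tert-butyldimethylsilyl)oxy]-12,13,14,15,16-pentanorlabd-6-en-11-al F3. BH3·THF followed by NaBO3 would reduce the aldehyde and hydroborate C6=C7 from the α face at the less hindered C7, giving 2α-[(tert-butyldimethylsilyl)oxy]-12,13,14,15,16-pentanorlabdane-7α,11-diol F4. Dess–Martin oxidation of both hydroxyls and K2CO3/MeOH equilibration at C8 would give 2α-[(tert-butyldimethylsilyl)oxy]-7-oxo-12,13,14,15,16-pentanorlabdan-11-al F5. NaBH4 at −78 °C would reduce only the aldehyde and return to 19.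

**Step 25.** The inside C11 substituent of the Z-diene disfavours the s-cis conformer, so the cycloaddition may be sluggish and thermal Z-to-E isomerisation could compete. The remote decalin discriminates the diene faces poorly. The opposing pull of the Q1 carbonyl could lead C15 to bond to Q5, giving the regioisomer.

Fallback, from bis-silyl ether 34 and quinone 41 to 42: catalyst control replaces substrate control. Quinone 41 would be silylated at the free 7-hydroxyl (TBSCl, imidazole) to 2-{7-[(tert-butyldimethylsilyl)oxy]-5-hydroxy-4-oxo-4H-chromen-2-yl}-5-methoxy-1,4-benzoquinone F6. Triene 34 and F6 would be combined at −78 to −40 °C in CH2Cl2 under a chiral cationic oxazaborolidine Lewis acid (triflimide-activated). This binds the more basic Q4 carbonyl, which makes Q6 the electrophilic carbon and selects the quinone face, and should give 2,7,7′-tris-O-(tert-butyldimethylsilyl)dichrostachine B F7. HF·pyridine in THF/pyridine would remove the three silyl groups to give 42.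

**Step 14 (with steps 12 and 13).** Syn elimination toward C9–H would compete if the eclipsing penalty is smaller than argued, giving the endocyclic enone. Partial enolisation toward C6 in step 12 would misplace the selenium.

Fallback, from enol ether 21 back to enone 24: an anti elimination replaces the syn elimination. Rubottom oxidation of 21 (mCPBA, NaHCO3, CH2Cl2, −20 °C, then mild desilylation) would give, by α-face epoxidation, 2α-[(tert-butyldimethylsilyl)oxy]-8α-hydroxy-11-iodo-12,13,14,15,16-pentanorlabdan-7-one F8. SOCl2/pyridine at −30 °C would then eliminate the equatorial tertiary hydroxyl by an E2 path, for which only the C17 hydrogens can be antiperiplanar, giving 24.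

**Step 18.** Transmetalation of the hindered B-alkyl group may be slow, so protodeboronation or β-hydride elimination from the alkylpalladium intermediate (toward C9) could dominate.

Fallback, from iodide 26 back to allylic alcohol 32: the Z alkene is made by olefination at C12=C13 instead of coupling at C11–C12. Alkyllithium 30, generated as in step 18, would be quenched with DMF to 2α,7β-bis[(tert-butyldimethylsilyl)oxy]-13,14,15,16-tetranorlabd-8(17)-en-12-al F9. Still–Gennari olefination with methyl 2-[bis(2,2,2-trifluoroethoxy)phosphoryl]propanoate (KHMDS, 18-crown-6, THF, −78 °C) would give methyl (12Z)-2α,7β-bis[(tert-butyldimethylsilyl)oxy]-15-norlabda-8(17),12-dien-14-oate F10. DIBAL-H would reduce it to 32.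

**Step 24.** The free phloroglucinol-type ring A, or the product quinone, may be oxidised further by the cerium reagent.

Fallback, from flavone 40 to 42: the phenols are masked through the oxidation and the cycloaddition. Ac2O/pyridine/DMAP would give 5,7-diacetoxy-2-(2,4,5-trimethoxyphenyl)-4H-chromen-4-one F11. Oxidative demethylation as in step 24 would give 2-(5,7-diacetoxy-4-oxo-4H-chromen-2-yl)-5-methoxy-1,4-benzoquinone F12. Cycloaddition with 35 as in step 25 would give dichrostachine B 5′,7′-diacetate F13. NH4OAc in aqueous MeOH at rt would cleave the two aryl acetates to give 42.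

## Further compounds

F1 | step 9 | tert-butyl{[(1E,4S,7E,9E)-1-iodo-2,6,6-trimethylundeca-1,7,9-trien-4-yl]oxy}dimethylsilane | C/C=C/C=C/C(C)(C)C[C@H](O[Si](C)(C)C(C)(C)C)C/C(C)=C/I
F2 | step 9 | (2E,5R,8E,10E)-5-[(tert-butyldimethylsilyl)oxy]-3,7,7-trimethyldodeca-2,8,10-trienal | O=C/C=C(\C)C[C@@H](O[Si](C)(C)C(C)(C)C)CC(C)(C)/C=C/C=C/C
F3 | step 9 | 2α-[(tert-butyldimethylsilyl)oxy]-12,13,14,15,16-pentanorlabd-6-en-11-al (8β-methyl) | C[C@H]1C=C[C@H]2C(C)(C)C[C@H](O[Si](C)(C)C(C)(C)C)C[C@]2(C)[C@H]1C=O
F4 | step 9 | 2α-[(tert-butyldimethylsilyl)oxy]-12,13,14,15,16-pentanorlabdane-7α,11-diol (8β-methyl) | C[C@H]1[C@H](O)C[C@H]2C(C)(C)C[C@H](O[Si](C)(C)C(C)(C)C)C[C@]2(C)[C@H]1CO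
F5 | step 9 | 2α-[(tert-butyldimethylsilyl)oxy]-7-oxo-12,13,14,15,16-pentanorlabdan-11-al (8α-methyl) | C[C@@H]1C(=O)C[C@H]2C(C)(C)C[C@H](O[Si](C)(C)C(C)(C)C)C[C@]2(C)[C@H]1C=O
F6 | step 25 | 2-{7-[(tert-butyldimethylsilyl)oxy]-5-hydroxy-4-oxo-4H-chromen-2-yl}-5-methoxy-1,4-benzoquinone | COC1=CC(=O)C(c2cc(=O)c3c(O)cc(O[Si](C)(C)C(C)(C)C)cc3o2)=CC1=O
F7 | step 25 | 2,7,7′-tris-O-(tert-butyldimethylsilyl)dichrostachine B | C=C1[C@@H](O[Si](C)(C)C(C)(C)C)C[C@H]2C(C)(C)C[C@H](O[Si](C)(C)C(C)(C)C)C[C@]2(C)[C@H]1C[C@@H]1C(C)=CC[C@H]2C(=O)C(OC)=CC(=O)[C@@]12c1cc(=O)c2c(O)cc(O[Si](C)(C)C(C)(C)C)cc2o1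
F8 | step 14 | 2α-[(tert-butyldimethylsilyl)oxy]-8α-hydroxy-11-iodo-12,13,14,15,16-pentanorlabdan-7-one | C[C@@]1(O)C(=O)C[C@H]2C(C)(C)C[C@H](O[Si](C)(C)C(C)(C)C)C[C@]2(C)[C@H]1CI
F9 | step 18 | 2α,7β-bis[(tert-butyldimethylsilyl)oxy]-13,14,15,16-tetranorlabd-8(17)-en-12-al | C=C1[C@@H](O[Si](C)(C)C(C)(C)C)C[C@H]2C(C)(C)C[C@H](O[Si](C)(C)C(C)(C)C)C[C@]2(C)[C@H]1CC=O
F10 | step 18 | methyl (12Z)-2α,7β-bis[(tert-butyldimethylsilyl)oxy]-15-norlabda-8(17),12-dien-14-oate | C=C1[C@@H](O[Si](C)(C)C(C)(C)C)C[C@H]2C(C)(C)C[C@H](O[Si](C)(C)C(C)(C)C)C[C@]2(C)[C@H]1C/C=C(/C)C(=O)OC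
F11 | step 24 | 5,7-diacetoxy-2-(2,4,5-trimethoxyphenyl)-4H-chromen-4-one | COc1cc(OC)c(-c2cc(=O)c3c(OC(C)=O)cc(OC(C)=O)cc3o2)cc1OC
F12 | step 24 | 2-(5,7-diacetoxy-4-oxo-4H-chromen-2-yl)-5-methoxy-1,4-benzoquinone | COC1=CC(=O)C(c2cc(=O)c3c(OC(C)=O)cc(OC(C)=O)cc3o2)=CC1=O
F13 | step 24 | dichrostachine B 5′,7′-diacetate | C=C1[C@@H](O)C[C@H]2C(C)(C)C[C@H](O)C[C@]2(C)[C@H]1C[C@@H]1C(C)=CC[C@H]2C(=O)C(OC)=CC(=O)[C@@]12c1cc(=O)c2c(OC(C)=O)cc(OC(C)=O)cc2o1
A1 | alternative 1 | dichrostachine B protected as the 2,7-bis(tert-butyldimethylsilyl) ether and the chromone 5,7-bis(methoxymethyl) ether | C=C1[C@@H](O[Si](C)(C)C(C)(C)C)C[C@H]2C(C)(C)C[C@H](O[Si](C)(C)C(C)(C)C)C[C@]2(C)[C@H]1C[C@@H]1C(C)=CC[C@H]2C(=O)C(OC)=CC(=O)[C@@]12c1cc(=O)c2c(OCOC)cc(OCOC)cc2o1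
A2 | alternative 1 | ring C/D adduct carrying an ethynyl group on the quaternary ring-fusion carbon in place of the chromone (2,7-bis-silyl ether) | C=C1[C@@H](O[Si](C)(C)C(C)(C)C)C[C@H]2C(C)(C)C[C@H](O[Si](C)(C)C(C)(C)C)C[C@]2(C)[C@H]1C[C@@H]1C(C)=CC[C@H]2C(=O)C(OC)=CC(=O)[C@@]12C#C
A3 | alternative 1 | 2-iodo-3,5-bis(methoxymethoxy)phenol | COCOc1cc(O)c(I)c(OCOC)c1
A4 | alternative 2 | bridged tricyclic lactone with C5=C6 and C8=C9 alkenes (C11 carbonyl joined to the C2 oxygen) | CC1=C2C(=O)O[C@@H]3C[C@@]2(C)C(=CC1)C(C)(C)C3
A5 | alternative 2 | (1R)-4-ethenyl-3,5,5-trimethylcyclohex-3-en-1-yl but-2-ynoate | CC#CC(=O)O[C@@H]1CC(C)=C(C=C)C(C)(C)C1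
A6 | alternative 3 | 3β-hydroxydrim-8(12)-en-11-yl acetate | C=C1CC[C@H]2C(C)(C)[C@@H](O)CC[C@]2(C)[C@H]1COC(C)=O
A7 | alternative 3 | (2E,6E,10S)-10,11-epoxyfarnesyl acetate | CC(=O)OC/C=C(\C)CC/C=C(\C)CC[C@@H]1OC1(C)C
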